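**Plan**
1. Retrosynthesis: the benzyl ethers and the C4–O bond come off first (back to an achiral C3=C4 isoflav-3-ene), then the C3–C1′ bond to ring B, and last, together, the two bonds that tie ring A to the pyran ring, C8a–O1 and C4a–C4.
2. Enabling feature: on ring A, O1 (on C8a) is para to the C6 oxygen with the C7/C8 methoxyls between them. Ring A is therefore the aromatised form of a 2,3-dimethoxy-p-quinone monoketal with C8a as ketal carbon and C4a as dienone β-carbon, and C4 is a carbonyl-level carbon 1,3 to O1.
3. Forward: 2,3,4-trimethoxyphenol is dearomatised oxidatively in the presence of 3-hydroxypropanal, a carbene-catalysed Stetter closure joins C4 to C4a, and loss of methanol re-aromatises ring A, all in one flask, to give the chroman-4-one; O-methylation completes ring A.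
4. Ring B, made from 2,3-dimethoxy-1,4-benzoquinone as a dibenzyl-protected aryl bromide, is joined at C3 by Pd-catalysed ketone α-arylation; reduction and dehydration give the isoflav-3-ene.
5. Stereochemistry: both centres come from one reagent-controlled step, asymmetric hydroboration–oxidation of the C3=C4 alkene with pinene-derived IpcBH2. Syn addition (H to C3, B to C4) fixes 3,4-trans; the chiral borane fixes 3S,4R.
6. Neutral hydrogenolysis of the benzyl ethers frees the ring B hydroquinone.

Key step: step 1

Assumption (chemistry): 3-hydroxypropanal (2) is taken as a purchasable reagent and used as a dried CH2Cl2 solution, in which its dimer equilibrates with the monomer.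

**Step 1**
Reactants: 1 2,3,4-trimethoxyphenol; 2 3-hydroxypropanal
Product: 5 6-hydroxy-7,8-dimethoxychroman-4-one, via mixed quinone monoketal 3 (not isolated), via Stetter adduct 4 (not isolated)
Conditions: PhI(OAc)2 (1.05 equiv), 2 (2 equiv), CH2Cl2, 0 °C; then C6F5-pyrrolotriazolium tetrafluoroborate (20 mol%), Et3N, rt; then DBU, rt
Reagents that add atoms: none
Why: Proposed new method: PhI(OAc)2 oxidises phenol 1 to a phenoxenium ion that alcohol 2 should trap at the para, methoxy-bearing carbon to give mixed quinone monoketal 3 (O1–C8a formed); the carbene then turns the tethered aldehyde into a Breslow acyl-anion equivalent that adds through C4 to the adjacent unsubstituted dienone β-carbon (C4–C4a formed, adduct 4), and base-induced E1cB loss of methanol from the ketal carbon, now β to the new C4 ketone, followed by enolisation of the C6 ketone returns aromatic ring A. The closest known reaction type is the intramolecular Stetter reaction of O-tethered aldehydes onto 4-alkoxycyclohexa-2,5-dienones obtained by PhI(OAc)2 oxidation of para-substituted phenols; untested here are the quinone monoketal as acceptor, the in-flask ketalisation with a functional alcohol and the eliminative rearomatisation. The pyranone ring closes by 6-exo-trig conjugate addition. No stereocentre is set, since the two sp3 ring-fusion centres of 4 are erased on aromatisation, so an achiral carbene suffices. The step needs para rather than ortho ketalisation (the 4-methoxy carbon is the best cation-stabilising site of the phenoxenium ion), attack at C4a rather than at the other enone β-carbon (that one carries a methoxy group and is a deactivated vinylogous ester), and expulsion of methoxide rather than of ring oxygen O1 (in the C4=C4a enolate of 4 the exocyclic C8a–OMe bond can lie parallel to the π system whereas the endocyclic C8a–O1 bond lies near its nodal plane).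

**Step 2**
Reactants: 5 6-hydroxy-7,8-dimethoxychroman-4-one
Product: 6 6,7,8-trimethoxychroman-4-one
Conditions: MeI, K2CO3, acetone, 50 °C
Reagents that add atoms: iodomethane, CI
Why: Williamson O-methylation should be selective for the phenol, which carbonate deprotonates fully while the ketone α-CH2 is barely touched; no stereocentre is involved.

**Step 3**
Reactants: 7 2,3-dimethoxy-1,4-benzoquinone
Product: 9 1,4-bis(benzyloxy)-2,3-dimethoxybenzene, via 2,3-dimethoxyhydroquinone 8 (not isolated)
Conditions: Na2S2O4, THF/H2O, rt; then BnBr, KOH, Bu4NBr, rt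
Reagents that add atoms: benzyl bromide, BrCc1ccccc1
Why: Reductive alkylation of a quinone: dithionite reduction followed by phase-transfer Williamson benzylation in the same flask should protect the air-sensitive hydroquinone without isolating it.

**Step 4**
Reactants: 9 1,4-bis(benzyloxy)-2,3-dimethoxybenzene
Product: 10 1-bromo-2,5-bis(benzyloxy)-3,4-dimethoxybenzene
Conditions: NBS (1.0 equiv), MeCN, 0 °C
Reagents that add atoms: N-bromosuccinimide, O=C1CCC(=O)N1Br
Why: Electrophilic aromatic bromination of the electron-rich tetra-alkoxybenzene; the two ring C–H positions are equivalent, so a single monobromide should form, and the first bromine deactivates the ring against a second.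

**Step 5**
Reactants: 6 6,7,8-trimethoxychroman-4-one; 10 1-bromo-2,5-bis(benzyloxy)-3,4-dimethoxybenzene
Product: 11 rac-3-[2,5-bis(benzyloxy)-3,4-dimethoxyphenyl]-6,7,8-trimethoxychroman-4-one
Conditions: Pd2(dba)3 (2 mol%), XPhos (5 mol%), K3PO4, toluene, 90 °C
Reagents that add atoms: none
Why: Pd-catalysed ketone α-arylation (enolate arylation of a chroman-4-one to an isoflavanone) should install ring B at C3; the mild phosphate base limits retro-oxa-Michael ring opening, the ortho-benzyloxy group disfavours a second arylation, and the new C3 centre is left racemic on purpose.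

**Step 6**
Reactants: 11 rac-3-[2,5-bis(benzyloxy)-3,4-dimethoxyphenyl]-6,7,8-trimethoxychroman-4-one
Product: 13 3-[2,5-bis(benzyloxy)-3,4-dimethoxyphenyl]-6,7,8-trimethoxy-2H-chromene, via isoflavan-4-ol mixture 12 (not isolated)
Conditions: NaBH4, MeOH/THF, 0 °C; then TsOH (cat.), toluene, 50 °C
Reagents that add atoms: none
Why: Carbonyl reduction followed by acid-catalysed E1 dehydration of the electron-rich benzylic alcohol should give the stilbene-like C3=C4 alkene; no stereocontrol is needed because both centres of 12 are erased.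

**Step 7**
Reactants: 13 3-[2,5-bis(benzyloxy)-3,4-dimethoxyphenyl]-6,7,8-trimethoxy-2H-chromene
Product: 15 (3S,4R)-3-[2,5-bis(benzyloxy)-3,4-dimethoxyphenyl]-6,7,8-trimethoxychroman-4-ol, via chromanyl(isopinocampheyl)borane 14 (not isolated)
Conditions: IpcBH2 (from (+)-α-pinene), THF, −25 °C; then NaOH, H2O2, 0 °C to rt
Reagents that add atoms: hydrogen peroxide, OO
Why: Asymmetric hydroboration–oxidation of a trisubstituted aryl alkene: boron should go to the less substituted C4 and hydrogen to C3 on the same face, and C–B oxidation with retention then places the C4 hydroxyl trans to the C3 aryl, while the chiral borane selects the face that gives 3S,4R by analogy with 1-arylcycloalkenes, which give (1S,2R)-trans-2-arylcycloalkanols with this reagent.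

**Step 8**
Reactants: 15 (3S,4R)-3-[2,5-bis(benzyloxy)-3,4-dimethoxyphenyl]-6,7,8-trimethoxychroman-4-ol
Product: 16 (3S,4R)-3-(2,5-dihydroxy-3,4-dimethoxyphenyl)-6,7,8-trimethoxychroman-4-ol (CNP0111047.1)
Conditions: H2 (1 atm), 10% Pd/C, EtOAc, rt
Reagents that add atoms: none
Why: Catalytic hydrogenolysis of the two aryl benzyl ethers under neutral conditions should leave the secondary benzylic C4–OH and both stereocentres untouched and avoids acid, which would close the 2′-OH onto C4.

**Compound list**
1 | 2,3,4-trimethoxyphenol | COc1ccc(O)c(OC)c1OC | starting material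
2 | 3-hydroxypropanal | OCCC=O | starting material
3 | 2,3,4-trimethoxy-4-(3-oxopropoxy)cyclohexa-2,5-dien-1-one (mixed quinone monoketal) | O=CCCOC1(OC)C=CC(=O)C(OC)=C1OC | intermediate
4 | 7,8,8a-trimethoxy-2,3,4a,8a-tetrahydro-4H-chromene-4,6(5H)-dione (cis-fused Stetter adduct, racemic) | COC1=C(OC)C2(OC)OCCC(=O)C2CC1=O | intermediate
5 | 6-hydroxy-7,8-dimethoxychroman-4-one | O=C1CCOc2c(OC)c(OC)c(O)cc12 | intermediate
6 | 6,7,8-trimethoxychroman-4-one | O=C1CCOc2c(OC)c(OC)c(OC)cc12 | intermediate
7 | 2,3-dimethoxy-1,4-benzoquinone | COC1=C(OC)C(=O)C=CC1=O | starting material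
8 | 2,3-dimethoxyhydroquinone (2,3-dimethoxybenzene-1,4-diol) | COc1c(O)ccc(O)c1OC | intermediate
9 | 1,4-bis(benzyloxy)-2,3-dimethoxybenzene | COc1c(OC)c(OCc2ccccc2)ccc1OCc1ccccc1 | intermediate
10 | 1-bromo-2,5-bis(benzyloxy)-3,4-dimethoxybenzene | COc1c(OC)c(OCc2ccccc2)c(Br)cc1OCc1ccccc1 | intermediate
11 | rac-3-[2,5-bis(benzyloxy)-3,4-dimethoxyphenyl]-6,7,8-trimethoxychroman-4-one | COc1cc2c(c(OC)c1OC)OCC(c1cc(OCc3ccccc3)c(OC)c(OC)c1OCc1ccccc1)C2=O | intermediate
12 | 3-[2,5-bis(benzyloxy)-3,4-dimethoxyphenyl]-6,7,8-trimethoxychroman-4-ol (mixture of stereoisomers) | COc1cc2c(c(OC)c1OC)OCC(c1cc(OCc3ccccc3)c(OC)c(OC)c1OCc1ccccc1)C2O | intermediate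
13 | 3-[2,5-bis(benzyloxy)-3,4-dimethoxyphenyl]-6,7,8-trimethoxy-2H-chromene | COc1cc2c(c(OC)c1OC)OCC(c1cc(OCc3ccccc3)c(OC)c(OC)c1OCc1ccccc1)=C2 | intermediate
14 | {(3S,4R)-3-[2,5-bis(benzyloxy)-3,4-dimethoxyphenyl]-6,7,8-trimethoxychroman-4-yl}(isopinocampheyl)borane, boron at C4 trans to the C3 aryl | C[C@H]1[C@H](B[C@H]4c5cc(OC)c(OC)c(OC)c5OC[C@@H]4c6cc(OCc7ccccc7)c(OC)c(OC)c6OCc8ccccc8)C[C@@H]2C[C@H]1C2(C)C | intermediate
15 | (3S,4R)-3-[2,5-bis(benzyloxy)-3,4-dimethoxyphenyl]-6,7,8-trimethoxychroman-4-ol | COc1cc2c(c(OC)c1OC)OC[C@H](c1cc(OCc3ccccc3)c(OC)c(OC)c1OCc1ccccc1)[C@H]2O | intermediate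
16 | (3S,4R)-3-(2,5-dihydroxy-3,4-dimethoxyphenyl)-6,7,8-trimethoxychroman-4-ol | COc1cc2c(c(OC)c1OC)OC[C@H](c1cc(O)c(OC)c(OC)c1O)[C@H]2O | target

**Step count**
Total steps: 8. Longest linear sequence: 6 (steps 1, 2, 5, 6, 7, 8; the branch through steps 3 and 4 is equally long).

**Steps most likely to fail**

Step 1 (proposed new method). The phenoxenium ion may be trapped poorly by the alcohol. The tethered aldehyde may be lost by β-elimination before the carbene closes the ring. The final elimination may expel the ring oxygen instead of methanol. Fallback with known chemistry, setting out from 1 and returning at 6: O-alkylation of 1 with 3-chloropropanoic acid (NaOH, water, reflux) gives 3-(2,3,4-trimethoxyphenoxy)propanoic acid F1. Friedel–Crafts cycloacylation of F1 (polyphosphoric acid, 70 °C) at the only free ortho position gives 6 directly, so 5 and step 2 are bypassed.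

Step 7. The chiral borane may discriminate the alkene faces poorly, or boron may be placed partly at C3. Fallback setting out from 11 and returning at 15: asymmetric transfer hydrogenation with dynamic kinetic resolution (RuCl[(S,S)-TsDPEN](p-cymene), HCO2H/Et3N) should funnel the racemic, C3-epimerisable ketone into (3S,4S)-3-[2,5-bis(benzyloxy)-3,4-dimethoxyphenyl]-6,7,8-trimethoxychroman-4-ol F4, the cis alcohol. Mitsunobu inversion at C4 (4-nitrobenzoic acid, PPh3, DIAD, THF) gives (3S,4R)-3-[2,5-bis(benzyloxy)-3,4-dimethoxyphenyl]-6,7,8-trimethoxychroman-4-yl 4-nitrobenzoate F5, and methanolysis (K2CO3, MeOH) gives 15.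

Step 5. Oxidative addition to the hindered, electron-rich bromide may be slow, the chromanone may ring-open under base, or over-arylation may occur. Fallback setting out from 6 and 7 and returning at 11, using the quinone itself as the aryl electrophile: silylation of 6 (TMSOTf, Et3N, CH2Cl2, 0 °C) gives 6,7,8-trimethoxy-4-(trimethylsilyloxy)-2H-chromene F2. Mukaiyama–Michael addition of F2 to quinone 7 (BF3·OEt2, CH2Cl2, −78 °C), with tautomerisation of the adduct, gives 3-(2,5-dihydroxy-3,4-dimethoxyphenyl)-6,7,8-trimethoxychroman-4-one F3. Benzylation of F3 (BnBr, K2CO3, DMF) gives 11, so steps 3 and 4 are not needed.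

**Further compounds**
F1 | step 1 | 3-(2,3,4-trimethoxyphenoxy)propanoic acid | COc1ccc(OCCC(=O)O)c(OC)c1OC
F2 | step 5 | 6,7,8-trimethoxy-4-(trimethylsilyloxy)-2H-chromene | COc1cc2c(c(OC)c1OC)OCC=C2O[Si](C)(C)C
F3 | step 5 | 3-(2,5-dihydroxy-3,4-dimethoxyphenyl)-6,7,8-trimethoxychroman-4-one | COc1cc2c(c(OC)c1OC)OCC(c1cc(O)c(OC)c(OC)c1O)C2=O
F4 | step 7 | (3S,4S)-3-[2,5-bis(benzyloxy)-3,4-dimethoxyphenyl]-6,7,8-trimethoxychroman-4-ol | COc1cc2c(c(OC)c1OC)OC[C@H](c1cc(OCc3ccccc3)c(OC)c(OC)c1OCc1ccccc1)[C@@H]2O
F5 | step 7 | (3S,4R)-3-[2,5-bis(benzyloxy)-3,4-dimethoxyphenyl]-6,7,8-trimethoxychroman-4-yl 4-nitrobenzoate | COc1cc2c(c(OC)c1OC)OC[C@H](c1cc(OCc3ccccc3)c(OC)c(OC)c1OCc1ccccc1)[C@H]2OC(=O)c1ccc(cc1)[N+](=O)[O-]
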